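Readings and results are simulated with made-up constants, and the scatter is random.

We weigh G and Z, so our first idea is to take their ratio as the preference of L for E over D. It won't do: in winter G over Z is 1.44 after 1.00 h but 1.11 after 15.0 h, so this ratio drifts as the flask proceeds.

in all of them: E 0.20 M; D 0.20 M
- midnight: Q 0.60 M; L 0.63 mM; run made earlier
- winter: Q 0.60 M; L 5.5 mM; run made earlier
- alder: Q 0.600 M; L 0.50 mM; time 15 h
- cedar: Q 0.600 M; L 1.0 mM; time 15 h
- oak: Q 0.600 M; L 2.0 mM; time 15 h
- larch: Q 0.600 M; L 4.0 mM; time 15 h

- midnight (time / h: G / %, Z / %): 1.33: 3.4, 1.6; 2.00: 5.2, 2.3; 3.00: 6.5, 3.9; 5.00: 9.8, 6.5; 10.0: 14.5, 10.5; 15.0: 19.5, 13.0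
- winter (time / h: G / %, Z / %): 1.00: 15.6, 10.8; 3.00: 30.6, 22.8; 5.00: 37.7, 30.1; 8.00: 43.8, 34.8; 12.0: 46.4, 39.3; 15.0: 46.1, 41.6

(each reading ± 0.5 percentage points)

- excess of G over Z at the end for alder, cedar, oak, larch, in this order
- how that number moves from the first to the last of them (falls all the way / rises, then falls / hardly changes / falls, then rises / rises all the way)

If the suspects stand, the steps to G and to Z carry the same Q and the same L, and both cancel when one rate is divided by the other. What stays constant is then the selectivity factor s, the logarithm of the fraction of E left over the logarithm of the fraction of D left. Each reading counts against both charges, so against its own charge it weighs double. The end of midnight gives 1.64. The end of winter gives 1.43, but by the readings 7.80% of E is left there, a small remainder for readings with a scatter of 0.5 percentage points. So we read winter at 5.00 h instead, which gives 1.52, and we carry the mean, 1.58.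

With d the fraction of D left, E left is d raised to s, and the excess is the difference of these two fractions left over the sum of the two fractions used up. We still need d. Scaling ln d with L is the obvious move, but by their last readings midnight took ln d 1.47 times as far per unit of L as winter did, so one proportion does not fit both runs. We therefore scale each end flask from its nearest run. Alder, scaled from midnight, should keep about 78.7% of its D, which gives an estimated excess of 19.4%. Larch, scaled from winter, should keep about 27.3% of its D, which gives an estimated 9.06%.

The forecast, reckoned its own way, gives 19%, 17%, 13.5% and 9%, and says the excess falls all the way. Its ground: “Higher conversion erodes the excess, so it falls all the way.”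

The flasks give 19.2%, 16.6%, 12.8% and 8.17%: the excess falls all the way.

    Q + L + E → L + G (k = 130 L² mol⁻² h⁻¹)
    2 Q → J (k = 0.0320 L mol⁻¹ h⁻¹)
    Q + L + D → L + Z (k = 82.0 L² mol⁻² h⁻¹)

Larch at 15.0 h keeps 24% of its D, and that fraction raised to s gives 10.4% for E, where larch holds 10%. Cedar keeps 62% of its D, so the same power gives 47.0%, and cedar holds 47% of its E.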